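**Retrosynthetic overview**

1. Numbering: C1 = C(OH)(C7H2OBz), C2 = CH–OBz, C3=C4, C5 and C6 = CH–OAc (C6 next to C1). The strategy rests on the tertiary carbinol C1 beside oxygenated C6 in the six-membered carbocycle (an α-ketol retron) and on the cis C3=C4 bond of that ring.
2. Endgame: target ← O-2/O-7 benzoates and O-5/O-6 acetates ← trans-diol ← C6 ketone 16 by hydroxyl-directed reduction.
3. Key disconnection C1–C6: ketol 16 ← acyclic (Z)-keto aldehyde 15 by NHC-catalysed intramolecular crossed benzoin; this closes the only ring.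
4. 15 ← 1,6-diol 14 ← L-galactono-1,4-lactone, whose C1–C6 become C1–C6 of the target. Its erythro 3,4-diol gives the Z-alkene (Corey–Winter), its 5,6-anisylidene acetal gives the O-5 PMB ether and the C6 alcohol, and C7 is added at C1 as a hydroxymethyl Grignard equivalent.
5. Stereocentres: C2 and C5 come from the lactone, C1 is set in the benzoin, C6 in the directed reduction.

Key step: step 11

Assumption: the triazolium salt is taken as the antipode whose facial preference reinforces the substrate bias in step 11.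

Remark: the acetal carbon in 3–8 and 11–13, and the carbinol carbon that becomes the C1 ketone in 11–14, are epimer mixtures. Both centres are erased (steps 9 and 10), so their SMILES leave them undefined.

**Route**

Step 1
Reactants: 1 L-galactono-1,4-lactone; 2 4-methoxybenzaldehyde dimethyl acetal
Product: 3 5,6-O-(4-methoxybenzylidene)-L-galactono-1,4-lactone
Conditions: camphorsulfonic acid (cat.), DMF, 45 °C, reduced pressure
Reagents that add atoms: none
Why: Acid-catalysed transacetalisation should engage only the terminal 5,6-diol, because the ring 2,3-diol is trans and a 3,5-acetal would be trans-fused to the lactone; the new acetal carbon later becomes the PMB methylene.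

Step 2
Reactants: 3 5,6-O-(4-methoxybenzylidene)-L-galactono-1,4-lactone
Product: 4 2-O-(tert-butyldimethylsilyl)-5,6-O-(4-methoxybenzylidene)-L-galactono-1,4-lactone
Conditions: TBSCl (1.1 equiv), imidazole, DMF, −20 to 0 °C
Reagents that add atoms: tert-butyldimethylsilyl chloride, CC(C)(C)[Si](C)(C)Cl
Why: The hydroxyl alpha to the lactone carbonyl is the most acidic and most reactive secondary hydroxyl of aldono-1,4-lactones (the order seen in their partial acylations), so one equivalent of silyl chloride at low temperature should silylate O-2 and leave O-3 free.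

Step 3
Reactants: 4 2-O-(tert-butyldimethylsilyl)-5,6-O-(4-methoxybenzylidene)-L-galactono-1,4-lactone
Product: 5 2-O-(tert-butyldimethylsilyl)-N-methoxy-N-methyl-5,6-O-(4-methoxybenzylidene)-L-galactonamide
Conditions: MeNHOMe·HCl, AlMe3, CH2Cl2, 0 °C to rt; aq. potassium sodium tartrate
Reagents that add atoms: N,O-dimethylhydroxylamine hydrochloride, CNOC.Cl
Why: Weinreb aminolysis of the gamma-lactone with the aluminium amide opens the ring without touching C2, frees O-4 so that the erythro 3,4-diol is available, and stores C1 as an amide that can be reduced to the aldehyde.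

Step 4
Reactants: 5 2-O-(tert-butyldimethylsilyl)-N-methoxy-N-methyl-5,6-O-(4-methoxybenzylidene)-L-galactonamide
Product: 6 3,4-O-thiocarbonyl derivative of 5 (cyclic thionocarbonate)
Conditions: Im2C=S, DMAP (cat.), THF, rt
Reagents that add atoms: 1,1'-thiocarbonyldiimidazole, S=C(n1ccnc1)n1ccnc1
Why: A vicinal diol and thiocarbonyldiimidazole give the five-membered cyclic thionocarbonate (first half of the Corey–Winter olefination), the erythro diol placing the two chain ends cis on the new ring and the gamma-hydroxyl being tied up before it can relactonise.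

Step 5
Reactants: 6 cyclic thionocarbonate
Product: 7 (2S,3Z)-2-(tert-butyldimethylsilyloxy)-N-methoxy-4-[(4R)-2-(4-methoxyphenyl)-1,3-dioxolan-4-yl]-N-methylbut-3-enamide
Conditions: 1,3-dimethyl-2-phenyl-1,3,2-diazaphospholidine, THF, 40 °C
Reagents that add atoms: none
Why: The Corey–Winter syn-elimination (desulfurisation to the dioxolanylidene carbene, then cycloreversion with loss of CO2) is stereospecific, so the cis-disubstituted thionocarbonate should give the Z-alkene (the future C3=C4) without base.

Step 6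
Reactants: 7 Weinreb amide
Product: 8 (2S,3Z)-2-(tert-butyldimethylsilyloxy)-4-[(4R)-2-(4-methoxyphenyl)-1,3-dioxolan-4-yl]but-3-enal
Conditions: iBu2AlH, THF, −78 °C; aq. potassium sodium tartrate
Reagents that add atoms: none
Why: Weinreb amide reduction stops at the aldehyde through the chelated hemiaminal, and at −78 °C in THF the anisylidene acetal is not opened; the aldehyde is used at once because its alpha-carbon is also allylic.

Step 7
Reactants: 8 aldehyde; 9 (chloromethyl)(isopropoxy)dimethylsilane
Product: 12 (3S,4Z)-3-(tert-butyldimethylsilyloxy)-5-[(4R)-2-(4-methoxyphenyl)-1,3-dioxolan-4-yl]pent-4-ene-1,2-diol, via Grignard reagent 10 (not isolated), via beta-hydroxysilane 11 (not isolated)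
Conditions: 9, Mg, THF (gives 10); 8, THF, −78 to 0 °C; then KF, KHCO3, 30% H2O2, THF/MeOH, rt
Reagents that add atoms: hydrogen peroxide, OO
Why: The (isopropoxydimethylsilyl)methyl Grignard reagent is a hydroxymethyl anion equivalent that adds to the aldehyde, and the C–Si bond is then oxidised (Tamao–Fleming oxidation) under mild fluoride/peroxide conditions that the TBS ether, acetal and alkene should tolerate; this installs C7, and the new carbinol centre is destroyed in step 10.

Step 8
Reactants: 12 1,2-diol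
Product: 13 (3S,4Z)-1,3-bis(tert-butyldimethylsilyloxy)-5-[(4R)-2-(4-methoxyphenyl)-1,3-dioxolan-4-yl]pent-4-en-2-ol
Conditions: TBSCl (1.05 equiv), imidazole, CH2Cl2, 0 °C
Reagents that add atoms: tert-butyldimethylsilyl chloride, CC(C)(C)[Si](C)(C)Cl
Why: Silylation of a 1,2-diol with one equivalent of TBSCl is selective for the primary hydroxyl (O-7).

Step 9
Reactants: 13 acetal alcohol
Product: 14 (2R,3Z,5S)-5,7-bis(tert-butyldimethylsilyloxy)-2-(4-methoxybenzyloxy)hept-3-ene-1,6-diol
Conditions: iBu2AlH (4 equiv), CH2Cl2, −78 to 0 °C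
Reagents that add atoms: none
Why: In the regioselective reductive opening of a 4-methoxybenzylidene acetal, aluminium coordinates the less hindered primary oxygen, that C–O bond breaks and hydride reduces the oxocarbenium ion, so the PMB ether should end on the secondary allylic oxygen and the primary alcohol be free.

Step 10
Reactants: 14 1,6-diol
Product: 15 (2R,3Z,5S)-5,7-bis(tert-butyldimethylsilyloxy)-2-(4-methoxybenzyloxy)-6-oxohept-3-enal
Conditions: Dess–Martin periodinane, NaHCO3, CH2Cl2, 0 °C to rt
Reagents that add atoms: none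
Why: Dess–Martin oxidation under bicarbonate buffer converts the primary alcohol to the aldehyde and the secondary alcohol to the ketone without a base strong enough to epimerise the two allylic alpha-stereocentres or move the Z-alkene into conjugation.

Step 11
Reactants: 15 keto aldehyde
Product: 16 (2R,5S,6S)-6-hydroxy-2-(4-methoxybenzyloxy)-5-(tert-butyldimethylsilyloxy)-6-[(tert-butyldimethylsilyloxy)methyl]cyclohex-3-en-1-one
Conditions: cis-2-(pentafluorophenyl)-5a,10b-dihydro-4H,6H-indeno[2,1-b][1,2,4]triazolo[4,3-d][1,4]oxazin-2-ium tetrafluoroborate (20 mol %, matched enantiomer), iPr2NEt (20 mol %), toluene (0.02 M), 0 °C to rt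
Reagents that add atoms: none
Why: The carbene from the triazolium salt adds to the aldehyde, proton transfer gives the nucleophilic Breslow enaminol, and this attacks the ketone carbonyl in a 6-exo-trig closure that forms the C1–C6 bond and the cyclohexene ring before the carbene is expelled, leaving the C6 ketone and the C1 tertiary alcohol. The closest known reaction type is the enantioselective NHC-catalysed intramolecular crossed aldehyde–ketone benzoin giving six-membered tertiary alpha-ketols, carbohydrate-derived keto aldehydes included. The new stereocentre C1 is controlled by the C2 silyloxy group together with the catalyst: in the half-chair transition state the C2–O bond lies anti to the forming bond (polar Felkin–Anh arrangement) and the CH2OTBS group is equatorial, which places the new hydroxyl cis to O-2 and O-5, and the triazolium antipode is chosen to reinforce this face. The step needs cross- over homo-coupling and ketone facial selectivity: the first is secured because only the aldehyde can form the acyl anion equivalent and the Z-alkene holds the two carbonyls within reach at high dilution, the second by the substrate bias and catalyst just described. The amine base is weak and substoichiometric so that the two allylic alpha-hydrogens should not be epimerised.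

Step 12
Reactants: 16 alpha-ketol
Product: 17 (1R,2S,5R,6S)-2-(tert-butyldimethylsilyloxy)-1-[(tert-butyldimethylsilyloxy)methyl]-5-(4-methoxybenzyloxy)cyclohex-3-ene-1,6-diol (target numbering)
Conditions: Me4NBH(OAc)3, MeCN/AcOH, −30 to 0 °C
Reagents that add atoms: none
Why: In this hydroxyl-directed reduction (Evans–Saksena type) the C1 hydroxyl exchanges onto boron and delivers hydride to the face of the C6 carbonyl that it occupies, so the new C6 hydroxyl should be trans to O-1 and O-5; the acidic medium spares the alpha-stereocentre.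

Step 13
Reactants: 17 PMB ether diol
Product: 18 (1R,2S,5R,6S)-2-(tert-butyldimethylsilyloxy)-1-[(tert-butyldimethylsilyloxy)methyl]cyclohex-3-ene-1,5,6-triol (target numbering)
Conditions: DDQ, CH2Cl2/pH 7 buffer, 0 °C
Reagents that add atoms: none
Why: DDQ cleaves the PMB ether oxidatively, and the buffered water should intercept the oxocarbenium ion before a neighbouring hydroxyl closes an anisylidene acetal; silyl ethers and the alkene are inert.

Step 14
Reactants: 18 triol
Product: 19 (1R,2S,5R,6S)-5,6-diacetoxy-2-(tert-butyldimethylsilyloxy)-1-[(tert-butyldimethylsilyloxy)methyl]cyclohex-3-en-1-ol (target numbering)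
Conditions: Ac2O, pyridine, 0 °C to rt
Reagents that add atoms: acetic anhydride, CC(=O)OC(C)=O
Why: Acetylation in pyridine esterifies the two secondary hydroxyls, while the tertiary C1 hydroxyl, flanked by three substituted carbons, should not be acylated without DMAP or heat.

Step 15
Reactants: 19 diacetate
Product: 20 (1S,2S,5R,6S)-5,6-diacetoxy-1-(hydroxymethyl)cyclohex-3-ene-1,2-diol (target numbering)
Conditions: HF·pyridine, pyridine/THF, 0 °C to rt
Reagents that add atoms: none
Why: Acidic fluoride desilylation cleaves both TBS ethers and avoids the alkoxide intermediates that would let an acetyl group migrate from O-6 to O-1 or O-7.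

Step 16
Reactants: 20 triol diacetate
Product: 21 target
Conditions: BzCl, pyridine, DMAP (cat.), CH2Cl2, 0 °C to rt
Reagents that add atoms: benzoyl chloride, O=C(Cl)c1ccccc1
Why: Benzoylation acylates the primary C7 and the secondary allylic C2 hydroxyls and should again leave the hindered tertiary C1 hydroxyl free, giving the target.

**Compound list**

1 | L-galactono-1,4-lactone | OC[C@H](O)[C@H]1OC(=O)[C@@H](O)[C@@H]1O | starting material
2 | 4-methoxybenzaldehyde dimethyl acetal | COc1ccc(cc1)C(OC)OC | starting material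
3 | 5,6-O-(4-methoxybenzylidene)-L-galactono-1,4-lactone | COc1ccc(cc1)C2OC[C@H](O2)[C@H]3OC(=O)[C@@H](O)[C@@H]3O | intermediate
4 | 2-O-(tert-butyldimethylsilyl)-5,6-O-(4-methoxybenzylidene)-L-galactono-1,4-lactone | COc1ccc(cc1)C2OC[C@H](O2)[C@H]3OC(=O)[C@@H](O[Si](C)(C)C(C)(C)C)[C@@H]3O | intermediate
5 | 2-O-(tert-butyldimethylsilyl)-N-methoxy-N-methyl-5,6-O-(4-methoxybenzylidene)-L-galactonamide | COc1ccc(cc1)C2OC[C@H](O2)[C@@H](O)[C@@H](O)[C@H](O[Si](C)(C)C(C)(C)C)C(=O)N(C)OC | intermediate
6 | 3,4-O-thiocarbonyl derivative of 5 (cyclic thionocarbonate) | COc1ccc(cc1)C2OC[C@H](O2)[C@H]3OC(=S)O[C@H]3[C@H](O[Si](C)(C)C(C)(C)C)C(=O)N(C)OC | intermediate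
7 | (2S,3Z)-2-(tert-butyldimethylsilyloxy)-N-methoxy-4-[(4R)-2-(4-methoxyphenyl)-1,3-dioxolan-4-yl]-N-methylbut-3-enamide | COc1ccc(cc1)C2OC[C@H](O2)/C=C\[C@H](O[Si](C)(C)C(C)(C)C)C(=O)N(C)OC | intermediate
8 | (2S,3Z)-2-(tert-butyldimethylsilyloxy)-4-[(4R)-2-(4-methoxyphenyl)-1,3-dioxolan-4-yl]but-3-enal | COc1ccc(cc1)C2OC[C@H](O2)/C=C\[C@H](O[Si](C)(C)C(C)(C)C)C=O | intermediate
9 | (chloromethyl)(isopropoxy)dimethylsilane | CC(C)O[Si](C)(C)CCl | starting material
10 | [(isopropoxy)dimethylsilyl]methylmagnesium chloride | CC(C)O[Si](C)(C)C[Mg]Cl | intermediate (not isolated)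
11 | (3S,4Z)-3-(tert-butyldimethylsilyloxy)-1-[isopropoxy(dimethyl)silyl]-5-[(4R)-2-(4-methoxyphenyl)-1,3-dioxolan-4-yl]pent-4-en-2-ol | COc1ccc(cc1)C2OC[C@H](O2)/C=C\[C@H](O[Si](C)(C)C(C)(C)C)C(O)C[Si](C)(C)OC(C)C | intermediate (not isolated)
12 | (3S,4Z)-3-(tert-butyldimethylsilyloxy)-5-[(4R)-2-(4-methoxyphenyl)-1,3-dioxolan-4-yl]pent-4-ene-1,2-diol | COc1ccc(cc1)C2OC[C@H](O2)/C=C\[C@H](O[Si](C)(C)C(C)(C)C)C(O)CO | intermediate
13 | (3S,4Z)-1,3-bis(tert-butyldimethylsilyloxy)-5-[(4R)-2-(4-methoxyphenyl)-1,3-dioxolan-4-yl]pent-4-en-2-ol | COc1ccc(cc1)C2OC[C@H](O2)/C=C\[C@H](O[Si](C)(C)C(C)(C)C)C(O)CO[Si](C)(C)C(C)(C)C | intermediate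
14 | (2R,3Z,5S)-5,7-bis(tert-butyldimethylsilyloxy)-2-(4-methoxybenzyloxy)hept-3-ene-1,6-diol | OC[C@H](OCc1ccc(OC)cc1)/C=C\[C@H](O[Si](C)(C)C(C)(C)C)C(O)CO[Si](C)(C)C(C)(C)C | intermediate
15 | (2R,3Z,5S)-5,7-bis(tert-butyldimethylsilyloxy)-2-(4-methoxybenzyloxy)-6-oxohept-3-enal | O=C[C@H](OCc1ccc(OC)cc1)/C=C\[C@H](O[Si](C)(C)C(C)(C)C)C(=O)CO[Si](C)(C)C(C)(C)C | intermediate
16 | (2R,5S,6S)-6-hydroxy-2-(4-methoxybenzyloxy)-5-(tert-butyldimethylsilyloxy)-6-[(tert-butyldimethylsilyloxy)methyl]cyclohex-3-en-1-one | O=C1[C@H](OCc2ccc(OC)cc2)C=C[C@H](O[Si](C)(C)C(C)(C)C)[C@@]1(O)CO[Si](C)(C)C(C)(C)C | intermediate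
17 | (1R,2S,5R,6S)-2-(tert-butyldimethylsilyloxy)-1-[(tert-butyldimethylsilyloxy)methyl]-5-(4-methoxybenzyloxy)cyclohex-3-ene-1,6-diol (target numbering) | COc1ccc(CO[C@@H]2C=C[C@H](O[Si](C)(C)C(C)(C)C)[C@@](O)(CO[Si](C)(C)C(C)(C)C)[C@H]2O)cc1 | intermediate
18 | (1R,2S,5R,6S)-2-(tert-butyldimethylsilyloxy)-1-[(tert-butyldimethylsilyloxy)methyl]cyclohex-3-ene-1,5,6-triol (target numbering) | O[C@@H]1C=C[C@H](O[Si](C)(C)C(C)(C)C)[C@@](O)(CO[Si](C)(C)C(C)(C)C)[C@H]1O | intermediate
19 | (1R,2S,5R,6S)-5,6-diacetoxy-2-(tert-butyldimethylsilyloxy)-1-[(tert-butyldimethylsilyloxy)methyl]cyclohex-3-en-1-ol (target numbering) | CC(=O)O[C@@H]1C=C[C@H](O[Si](C)(C)C(C)(C)C)[C@@](O)(CO[Si](C)(C)C(C)(C)C)[C@H]1OC(C)=O | intermediate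
20 | (1S,2S,5R,6S)-5,6-diacetoxy-1-(hydroxymethyl)cyclohex-3-ene-1,2-diol (target numbering) | CC(=O)O[C@@H]1C=C[C@H](O)[C@@](O)(CO)[C@H]1OC(C)=O | intermediate
21 | target | CC(=O)O[C@@H]1C=C[C@H](OC(=O)c2ccccc2)[C@@](O)(COC(=O)c2ccccc2)[C@H]1OC(C)=O | target

**Step count**

Total steps: 16. Longest linear sequence: 16 (from 1).

**Steps most likely to fail**

Step 11. What may go wrong: base-mediated epimerisation of the two alpha-stereocentres (each allylic and alpha to a carbonyl), migration of the alkene into conjugation before or after ring closure, or a low facial preference at the ketone. The fallback closes the same C1–C6 bond on a saturated keto aldehyde, in which the erythro diol is still masked as two triethylsilyl ethers, and makes the alkene after the ring. It sets out from 5 and comes back at 16. Silylation of 5 (TESOTf, 2,6-lutidine, CH2Cl2, −78 °C) should give the bis-TES amide F1. The operations of steps 6 to 10 should then give the aldehyde F2, the beta-hydroxysilane F3 (not isolated), the 1,2-diol F4, the primary silyl ether F5, the PMB-protected 1,6-diol F6 and the keto aldehyde F7, which has no allylic alpha-hydrogen. The same triazolium-catalysed benzoin (catalyst enantiomer matched to F7) should give the ketol F8. Pyridinium p-toluenesulfonate in MeOH should remove the two secondary TES ethers to give the cis-diol F9. Thiocarbonyldiimidazole should give the cyclic thionocarbonate F10, the tertiary hydroxyl not reacting, and the diazaphospholidine of step 5 should convert F10 into 16.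

Step 7. What may go wrong: the alpha-silyloxy, allylic aldehyde 8 enolises or epimerises under the basic Grignard reagent, the silyl group migrates to the neighbouring new alkoxide, or the beta-hydroxysilane undergoes Peterson elimination instead of oxidation. The fallback homologates at the ketone oxidation level and does not pass through 8. It sets out from 7 and comes back at 12. Chloromethyllithium generated in situ (ICH2Cl, MeLi·LiBr, THF, −78 °C) should add to the Weinreb amide to give the chloromethyl ketone F11. CsOAc in DMF should displace chloride to give the acetoxymethyl ketone F12. iBu2AlH in THF at −78 °C should reduce the ketone and cleave the acetate to give diol 12 with the acetal intact.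

Step 12. What may go wrong: the tertiary hydroxyl exchanges onto boron too slowly, so that reduction is sluggish or undirected hydride delivery gives the cis-diol. The fallback changes the directing group by inverting the order of steps 12 and 13. It sets out from 16 and comes back at 18. DDQ in buffered wet CH2Cl2 should remove the PMB ether to give the dihydroxy ketone F13, whose secondary C5 hydroxyl lies on the same face as the C1 hydroxyl and exchanges readily. Me4NBH(OAc)3 should then deliver hydride from that face and give triol 18.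

**Further compounds**

F1 | step 11 | 2-O-(tert-butyldimethylsilyl)-3,4-bis-O-(triethylsilyl)-N-methoxy-N-methyl-5,6-O-(4-methoxybenzylidene)-L-galactonamide | COc1ccc(cc1)C2OC[C@H](O2)[C@@H](O[Si](CC)(CC)CC)[C@@H](O[Si](CC)(CC)CC)[C@H](O[Si](C)(C)C(C)(C)C)C(=O)N(C)OC
F2 | step 11 | 2-O-(tert-butyldimethylsilyl)-3,4-bis-O-(triethylsilyl)-5,6-O-(4-methoxybenzylidene)-aldehydo-L-galactose | COc1ccc(cc1)C2OC[C@H](O2)[C@@H](O[Si](CC)(CC)CC)[C@@H](O[Si](CC)(CC)CC)[C@H](O[Si](C)(C)C(C)(C)C)C=O
F3 | step 11 | adduct of F2 with 10 (beta-hydroxysilane, carbinol epimers) | COc1ccc(cc1)C2OC[C@H](O2)[C@@H](O[Si](CC)(CC)CC)[C@@H](O[Si](CC)(CC)CC)[C@H](O[Si](C)(C)C(C)(C)C)C(O)C[Si](C)(C)OC(C)C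
F4 | step 11 | saturated 1,2-diol (3-O-TBS, 4,5-bis-O-TES, 6,7-O-anisylidene heptitol; C2 epimers) | COc1ccc(cc1)C2OC[C@H](O2)[C@@H](O[Si](CC)(CC)CC)[C@@H](O[Si](CC)(CC)CC)[C@H](O[Si](C)(C)C(C)(C)C)C(O)CO
F5 | step 11 | primary TBS ether of F4 | COc1ccc(cc1)C2OC[C@H](O2)[C@@H](O[Si](CC)(CC)CC)[C@@H](O[Si](CC)(CC)CC)[C@H](O[Si](C)(C)C(C)(C)C)C(O)CO[Si](C)(C)C(C)(C)C
F6 | step 11 | saturated 1,6-diol (O-5 PMB, O-2 and O-7 TBS, O-3 and O-4 TES; target numbering) | OC[C@H](OCc1ccc(OC)cc1)[C@@H](O[Si](CC)(CC)CC)[C@@H](O[Si](CC)(CC)CC)[C@H](O[Si](C)(C)C(C)(C)C)C(O)CO[Si](C)(C)C(C)(C)C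
F7 | step 11 | saturated keto aldehyde (3,4-bis-O-TES analogue of 15) | O=C[C@H](OCc1ccc(OC)cc1)[C@@H](O[Si](CC)(CC)CC)[C@@H](O[Si](CC)(CC)CC)[C@H](O[Si](C)(C)C(C)(C)C)C(=O)CO[Si](C)(C)C(C)(C)C
F8 | step 11 | cyclohexanone ketol with cis 3,4-bis(triethylsilyloxy) groups (saturated analogue of 16) | O=C1[C@H](OCc2ccc(OC)cc2)[C@@H](O[Si](CC)(CC)CC)[C@@H](O[Si](CC)(CC)CC)[C@H](O[Si](C)(C)C(C)(C)C)[C@@]1(O)CO[Si](C)(C)C(C)(C)C
F9 | step 11 | cis-3,4-diol from F8 | O=C1[C@H](OCc2ccc(OC)cc2)[C@@H](O)[C@@H](O)[C@H](O[Si](C)(C)C(C)(C)C)[C@@]1(O)CO[Si](C)(C)C(C)(C)C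
F10 | step 11 | 3,4-O-thiocarbonyl derivative of F9 | O=C1[C@H](OCc2ccc(OC)cc2)[C@H]3OC(=S)O[C@H]3[C@H](O[Si](C)(C)C(C)(C)C)[C@@]1(O)CO[Si](C)(C)C(C)(C)C
F11 | step 7 | (3S,4Z)-1-chloro-3-(tert-butyldimethylsilyloxy)-5-[(4R)-2-(4-methoxyphenyl)-1,3-dioxolan-4-yl]pent-4-en-2-one | COc1ccc(cc1)C2OC[C@H](O2)/C=C\[C@H](O[Si](C)(C)C(C)(C)C)C(=O)CCl
F12 | step 7 | (3S,4Z)-3-(tert-butyldimethylsilyloxy)-5-[(4R)-2-(4-methoxyphenyl)-1,3-dioxolan-4-yl]-2-oxopent-4-en-1-yl acetate | COc1ccc(cc1)C2OC[C@H](O2)/C=C\[C@H](O[Si](C)(C)C(C)(C)C)C(=O)COC(C)=O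
F13 | step 12 | (2R,5S,6S)-2,6-dihydroxy-5-(tert-butyldimethylsilyloxy)-6-[(tert-butyldimethylsilyloxy)methyl]cyclohex-3-en-1-one | O=C1[C@H](O)C=C[C@H](O[Si](C)(C)C(C)(C)C)[C@@]1(O)CO[Si](C)(C)C(C)(C)C
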